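The earlier runs and the new flask come from a simulation from invented constants, and the scatter is random.

Follow one molecule. It leaves starting material, waits, and then becomes product, and the question is how far along that path the flask stands at your mark, the moment when 5.0 % of the starting material is converted.

in all of them: starting material 0.050 M; free catalyst 0.1 mol%

| run | partner | second catalyst | remark |
|---|---|---|---|
| Monday's | 1.8 equiv | 0.25 mol% | run made earlier |
| Sunday's | 1.8 equiv | 1 mol% | run made earlier |
| flask | 1.80 equiv | 0.5 mol% |  |

| run | time / min | product / % | starting material / % |
|---|---|---|---|
| Monday's | 1.33 | 0.3 | 99.0 |
| Monday's | 2.00 | 0.3 | 98.6 |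
| Monday's | 3.00 | 0.2 | 97.8 |
| Monday's | 5.00 | 0.4 | 96.8 |
| Monday's | 10.0 | 0.6 | 92.7 |
| Monday's | 15.0 | 1.7 | 89.2 |
| Sunday's | 1.33 | 0 | 99.4 |
| Sunday's | 2.00 | 0.1 | 98.8 |
| Sunday's | 3.00 | 0.4 | 97.8 |
| Sunday's | 5.00 | 1.1 | 97.1 |
| Sunday's | 10.0 | 2.8 | 92.9 |
| Sunday's | 15.0 | 5.5 | 89.5 |

(each reading ± 0.3 percentage points)

- the numbers in the tables scatter with a standard deviation of 0.3 percentage points
- no earlier run changes the charge of free catalyst; that part of a forecast is a guess
- no earlier run changes the charge of partner; that part of a forecast is a guess
- "the catalyst" is free catalyst with its forms; second catalyst is a second catalyst

* apparent order in partner when 5.0 % of the starting material are converted (percent change of the rate of making product for one percent more partner charged)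
* apparent order in free catalyst when 5.0 % of the starting material are converted (percent change of the rate of making product for one percent more free catalyst charged)

At 15.0 min, Monday's run has 89.2 % starting material left and Sunday's 89.5 %, though their product stands at 1.7 % and 5.5 %. These two runs differ in second catalyst, so I take it to act on the waiting step. Those runs put the mark in the flask near 7.04 min.

Call product over starting material lost the finished part; I take it to grow early on in proportion to time and to second catalyst. Monday's run reads 0.157 at 15.0 min, a reading with the scatter of its small product figure. Scaling it to the flask's loading and mark gives 0.148: this is the finished share, the fraction of converted molecules that are already product.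

Now turn free catalyst up, supposing it speeds the first step. The mark comes sooner, the finished share shrinks, more molecules wait, and the rate follows the waiting molecules. By my reckoning the order is therefore about the finished share, 0.148.

Turn partner up. If it acts in the first step, its order is again 0.148. If the waiting step runs in proportion to it, its order is about 0.852. No earlier run changes either charge, so both are guesses, and I lean to the lower value.

The forecast gives 0.12 (−0.05 to 0.6) for free catalyst and 0.3 (0 to 1.1) for partner, reasoning, with I as its name for the intermediate, that “at fixed conversion I is nearly fixed however fast the first step runs”. My 0.148 is higher than its free-catalyst figure.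

The flask gives 0.097 for free catalyst and 0.14 for partner.

    partner + catalyst intermediate → second catalyst + product (k = 38.5 M⁻¹ s⁻¹)
    2 free catalyst ⇌ resting dimer, settled at all times (K = 39000 M⁻¹)
    second catalyst + open intermediate ⇌ catalyst intermediate (K = 5.50 M⁻¹, k = 3.77 M⁻¹ s⁻¹)
    starting material + free catalyst → free catalyst + open intermediate (k = 6.26 M⁻¹ s⁻¹)

In the flask, when 5.0 % of the starting material is converted, resting dimer, the catalyst's resting state, holds 60.6 % of the catalyst. Scaled in proportion to time, my finished share for the flask comes to 0.263 at 12.5 min. At that time the flask has 91.2 % starting material and 2.19 % product, a finished share of 0.249.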